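## The problem

The target is a chlorinated bisabolane-type diester in which a cyclohexane ring (C1 bears the chain, C2 is CH2, C3 carries chlorine, C4 the methyl and tertiary hydroxyl, C5 an angelate, C6 a free hydroxyl) is joined by the single C1–C7 bond to a five-carbon chain (C7 an exocyclic methylene carbon, C8 an angeloylated carbinol, C9 CH2, C10–C11 a trisubstituted epoxide). Nothing is fused or bridged, so the difficulty is stereochemical: five contiguous ring stereocentres (1R,3S,4S,5S,6S) and two chain stereocentres (8S,10R), separated from the ring by the sp2 carbon C7 and from each other by C9. On the ring the chain and the oxygens at C6, C5 and C4 lie on one face and chlorine on the other. This array can be relayed: O6 directs O5 (hydride anti to an axial O6), O5 directs the C4 oxygen (hydroxyl-directed epoxidation), and the epoxide directs chlorine (anti opening at C3). No relay reaches C8 or C10 once the ring exists, so C10 needs a reagent and C8 must either be set by a reagent or be bought and made to act while the ring forms. The groups are fragile: angelates isomerise to tiglates under nucleophilic catalysis and migrate to cis hydroxyls under base, the trans-diaxial chlorohydrin recloses to the epoxide in aqueous base, the side-chain epoxide opens with acid, and the C8 ester is allylic. The enabling feature is that C2–C5 with the C4 methyl are an intact isoprene unit and that C1 and C6 are cis, carrying the chain carbon C7 and an oxygen. Read as a C3=C4 cyclohexene, the ring is therefore the [4+2] adduct of isoprene and a Z alkene bearing the C7 acyl group and boron as a stand-in for O6.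

## Retrosynthesis

**28 ⇒ 27 ⇒ 26 ⇒ 24 + 25.** The O6–Si bond is cut last. With O6 masked to the end, the C5 angelate has no free cis neighbour to migrate to during the aqueous buffered epoxidation, and a triethylsilyl group leaves under buffered fluoride that spares epoxide, chlorohydrin and esters. Cutting the epoxide oxygen (27 ⇒ 26) and then the C10=C11 alkene (26 ⇒ 24 + 25) keeps C10 and the electron-rich prenyl alkene out of every earlier oxidation. The forward steps need reagent control at C10 and a metathesis that touches only the monosubstituted alkene.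

**24 ⇒ 23 + 15 ⇒ 22 ⇒ 21 ⇒ 20 ⇒ 19 ⇒ 18.** The C5 ester is cut to chlorohydrin 23 and the angeloyl donor 15. The C3–Cl bond is cut to epoxy alcohol 22, preferred over HOCl addition to the alkene because O5 can then choose the epoxide face and guide chloride to C3. The epoxide oxygen is cut to allylic alcohol 21. The C5–O bond goes back through enone 20 and alcohol 19 to the allylic C–H bond of cyclohexene 18. Each cut removes one stereocentre, and 18 keeps only C1, C6 and C8. The forward reactions must oxidise the ring CH2 next to the methyl-bearing alkene carbon and then pass stereochemistry from O6 to O5 to the epoxide to chlorine.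

**18 ⇒ 17 ⇒ 16 ⇒ 13 + 15 ⇒ 12 ⇒ 11; 15 ⇒ 14.** O6 is traced to a C–B bond (17 ⇒ 16), the C8 ester to alcohol 13 and mixed anhydride 15, and the C7 methylene to ketone 11. Anhydride 15 is cut at its anhydride C–O bond to angelic acid 14; it is made once and serves both acylations, so the Z alkene of the acid is exposed to activation a single time and never to a nucleophilic catalyst. Keeping O6 as boron while O8 is unmasked and esterified means the two secondary hydroxyls are never free together, so no orthogonal pair of silyl groups is needed. Methylenating first removes the ketone whose α-carbon C1 could epimerise and avoids a β-hydroxy ketone. The forward steps need a non-basic methylenation and a C–B oxidation with retention.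

**11 ⇒ 9 + 10.** Cutting C1–C2 and C5–C6 opens the ring to isoprene 10 and the (S,Z)-β-boryl enone 9. No other cut removes a ring and two stereocentres at once from purchasable C5 and C2 pieces. Its neighbours (C1–C6 aldol, C2–C3 or C4–C5 enolate closures) would leave the cis C1/C6 relationship to a separate step. The forward reaction must be para-selective, keep the Z geometry, and use one face of 9 as dictated by C8. A silyl ether is kept on O8 because a chelate would expose the opposite face.

**9 ⇒ 8 ⇒ 6 + 7 ⇒ 4 + 5 ⇒ 3 ⇒ 2 ⇒ 1.** The Z alkene is cut to its E isomer 8, and 8 to ynone 6 and diboron 7 (C–B bond). The ynone is cut to Weinreb amide 4 and ethynylmagnesium bromide 5. Amide 4 goes back by silylation and amidation to hydroxy acid 2, and 2 to L-allylglycine 1, which already holds C8 in the S configuration together with the allyl arm. This spares an auxiliary-based alkylation; the forward steps must keep C8 intact next to a carbonyl.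

## Roads not taken

**Alternative 1:** The cut is at C7/C8. The exocyclic methylene and the C8 carbinol come from epoxy alcohol A1 by turning its CH2OH into an iodide and opening reductively with zinc. A1 is made from the (E)-allylic alcohol A2 by epoxidation with Ti(OiPr)4, L-(+)-diethyl tartrate and tBuOOH.
- Merits: C8 is set by a reagent whose sense is predictable and independent of the ring. The prenyl group is already in place, and no hindered ketone has to be methylenated.
- Weak points: A2 already contains the complete chlorohydrin ring, so the five ring stereocentres must come from a separate, unspecified ring synthesis. Its trisubstituted alkene of defined E geometry sits on a branched ring carbon and is not easy to make. The free homoallylic C6 hydroxyl competes for titanium. The bulky ring substituent on the alkene slows the epoxidation and may be mismatched with the tartrate.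
- Comparison: on C8 this road is better, because reagent control there does not depend on a conformational argument. The chosen plan sets against it that its bought C8 stereocentre also fixes C1 and C6 in the step that makes the ring, so no second ring synthesis is needed.

**Alternative 2:** The cut is the C2–C3 ring bond. Catalytic Hg(OCOCF3)2 in aqueous acetone converts the sugar enol ether A4 into cyclohexanone A3 through a mercurio-enolate that adds to the former anomeric aldehyde.
- Merits: the all-cis oxygens at C4, C5 and C6 are bought from a carbohydrate, with secure absolute configuration. This is exactly where the chosen plan is weakest (steps 14–18, including a regiochemical gamble in the allylic oxidation).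
- Weak points: a 2-C-methyl talo-configured sugar is not available and costs many protection and inversion steps. The reaction uses divalent mercury. A3 is a β-hydroxy ketone prone to elimination. Its C3 hydroxyl must become chloride with net retention, again through an epoxide. The C1 ketone must be turned into a CH carrying the chain cis to O6, and C7, C8 and the rest of the chain are still to be made without help from the sugar.
- Comparison: better for O4/O5/O6, worse for C1–C7 and the chain. The chosen plan forms the C1–C7 relationship and the cis C1/C6 pair in one bond-forming event.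

**Alternative 3:** The cuts are C1–C2 and C4–C5. Keto ester A6 adds to chloroenone A7 and the adduct closes by aldol reaction to ketol A5 under a chiral bifunctional amine base.
- Merits: it is the most convergent route. Chlorine and the tertiary carbinol arrive with the building blocks, so no allylic oxidation, epoxidation or chloride opening is needed, and two achiral components give a ring with four stereocentres in one step. If the equilibrium favoured the needed isomer it would be clearly shorter than the chosen plan.
- Weak points: relative configuration rests on equilibration, and the needed isomer (chlorine and tertiary hydroxyl trans-diaxial) is not obviously the thermodynamic sink. C3 can only be corrected through retro-aldol. Enantiocontrol by a base is hard to hold through a reversible manifold. The α-chloro ketone intermediate invites enolate displacement of chloride and the ketol invites dehydration. The C6 ketone must still be reduced to the axial alcohol and the ester turned into C7/C8 with separate control of C8.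
- Comparison: the chosen plan is longer on the ring heteroatoms but each stereocentre comes from a step of known stereochemical course (suprafacial cycloaddition, axial hydride delivery, directed epoxidation, anti opening) and from one bought stereocentre.

Key step: step 7

Remarks on the chemistry (assumptions):
- Ring and chain are numbered C1–C11 as above throughout.
- Alcohol 19 is written as the C5 epimer expected from oxygen delivery anti to O6; either epimer, and any enone formed with it, converges at 20.
- The D-fructose-derived Shi ketone is taken to give the (R)-epoxide from the prenyl group, its usual sense for trisubstituted alkenes.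
- Mixed anhydride 15 is prepared once in step 10, in an amount that serves steps 11 and 19, and kept as a cold toluene solution under argon.

## Route

Step 1
Reactants: 1 (S)-2-aminopent-4-enoic acid (L-allylglycine)
Product: 2 (S)-2-hydroxypent-4-enoic acid
Conditions: NaNO2, 1 M H2SO4 (aq), 0 °C → rt
Reagents that add atoms: water, O
Why: Diazotisation of an α-amino acid; the carboxylate displaces N2 to an α-lactone that water opens, two inversions, so C8 keeps the S configuration.

Step 2
Reactants: 2 (S)-2-hydroxypent-4-enoic acid
Product: 3 (S)-2-hydroxy-N-methoxy-N-methylpent-4-enamide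
Conditions: MeNHOMe·HCl, EDC·HCl, HOBt, N-methylmorpholine, CH2Cl2, 0 °C → rt
Reagents that add atoms: N,O-dimethylhydroxylamine hydrochloride, CNOC.Cl
Why: Carbodiimide amide coupling to the Weinreb amide; the free α-hydroxyl is tolerated and C8 is not touched.

Step 3
Reactants: 3 (S)-2-hydroxy-N-methoxy-N-methylpent-4-enamide
Product: 4 (S)-2-[(tert-butyldimethylsilyl)oxy]-N-methoxy-N-methylpent-4-enamide
Conditions: TBSCl, imidazole, DMF, rt
Reagents that add atoms: tert-butyldimethylsilyl chloride, CC(C)(C)[Si](C)(C)Cl
Why: Standard silylation of a secondary alcohol; a bulky silyl ether is chosen because it will not chelate aluminium in step 7.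

Step 4
Reactants: 4 (S)-2-[(tert-butyldimethylsilyl)oxy]-N-methoxy-N-methylpent-4-enamide; 5 ethynylmagnesium bromide (HC≡CMgBr)
Product: 6 (S)-4-[(tert-butyldimethylsilyl)oxy]hept-6-en-1-yn-3-one
Conditions: THF, −20 → 0 °C; inverse quench into cold 1 M HCl
Reagents that add atoms: none
Why: Grignard addition to a Weinreb amide stops at the ketone through the chelated tetrahedral intermediate; the acidic inverse quench keeps the liberated amine from adding to the ynone.

Step 5
Reactants: 6 (S)-4-[(tert-butyldimethylsilyl)oxy]hept-6-en-1-yn-3-one; 7 bis(pinacolato)diboron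
Product: 8 (S,E)-4-[(tert-butyldimethylsilyl)oxy]-1-(4,4,5,5-tetramethyl-1,3,2-dioxaborolan-2-yl)hepta-1,6-dien-3-one
Conditions: CuCl (5 mol %), Xantphos (5 mol %), NaOtBu (10 mol %), MeOH (2 equiv), THF, 0 °C
Reagents that add atoms: none
Why: Copper-catalysed conjugate borylation of an ynone (syn borylcupration, then protonation by methanol) should give the E alkene with boron trans to the acyl group.

Step 6
Reactants: 8 (S,E)-4-[(tert-butyldimethylsilyl)oxy]-1-(4,4,5,5-tetramethyl-1,3,2-dioxaborolan-2-yl)hepta-1,6-dien-3-one
Product: 9 (S,Z)-4-[(tert-butyldimethylsilyl)oxy]-1-(4,4,5,5-tetramethyl-1,3,2-dioxaborolan-2-yl)hepta-1,6-dien-3-one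
Conditions: thioxanthone (5 mol %), MeCN, 402 nm LED, rt
Reagents that add atoms: none
Why: Triplet-sensitised geometric isomerisation of a β-boryl α,β-unsaturated carbonyl compound; in the Z isomer the carbonyl oxygen binds boron and takes it out of conjugation, so the Z isomer should be the poorer energy acceptor and accumulate.

Step 7
Reactants: 9 (S,Z)-4-[(tert-butyldimethylsilyl)oxy]-1-(4,4,5,5-tetramethyl-1,3,2-dioxaborolan-2-yl)hepta-1,6-dien-3-one; 10 isoprene
Product: 11 (2S)-2-[(tert-butyldimethylsilyl)oxy]-1-[(1S,6R)-4-methyl-6-(4,4,5,5-tetramethyl-1,3,2-dioxaborolan-2-yl)cyclohex-3-en-1-yl]pent-4-en-1-one (acyl and boryl groups cis)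
Conditions: Et2AlCl (1.1 equiv), isoprene (10 equiv), CH2Cl2, −78 → −30 °C; aq. KNaC4H4O6 work-up
Reagents that add atoms: none
Why: Et2AlCl binds the ketone oxygen of 9 and isoprene adds in a concerted, suprafacial [4+2] cycloaddition; the closest known reaction types are the Lewis-acid-promoted Diels–Alder reactions of isoprene with enones and of dienes with β-boryl acrylates. The cyclohexene ring closes by simultaneous formation of C1–C2 and C5–C6 on one face of the dienophile, an intermolecular cycloaddition and not a stepwise cyclisation. The cis relationship of the new stereocentres C1 and C6 is fixed by the Z geometry of 9, which is held s-cis because the s-trans form would press the boronate against C8. Their absolute configuration is controlled by C8: a silyl ether cannot chelate, so its C–O bond should lie anti to the complexed carbonyl, which puts the allyl arm over one face and the C8 hydrogen over the other, and the diene enters past the hydrogen. Regiochemistry follows from the polarised enone, whose β-carbon C6 bonds to the more nucleophilic terminus of isoprene (the CH2 attached to the methyl-bearing carbon), placing the acyl-bearing carbon para to the methyl and the alkene at C3=C4. Isoprene has no terminal substituents, so there is no endo/exo issue. The step therefore needs para regiochemistry, retention of the Z geometry and one dienophile face.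

Step 8
Reactants: 11 (2S)-2-[(tert-butyldimethylsilyl)oxy]-1-[(1S,6R)-4-methyl-6-(pinacolboryl)cyclohex-3-en-1-yl]pent-4-en-1-one
Product: 12 tert-butyldimethylsilyl ether of (3S)-2-[(1S,6R)-4-methyl-6-(pinacolboryl)cyclohex-3-en-1-yl]hexa-1,5-dien-3-ol
Conditions: Zn, CH2Br2, TiCl4, THF/CH2Cl2, 0 °C → rt
Reagents that add atoms: dibromomethane, BrCBr
Why: Takai–Lombardo methylenation with a gem-dizinc reagent and TiCl4 is non-basic, so C1 and C8 flanking the ketone should not epimerise, and boronate, silyl ether and alkenes are inert.

Step 9
Reactants: 12 silyl ether of (3S)-2-[(1S,6R)-4-methyl-6-(pinacolboryl)cyclohex-3-en-1-yl]hexa-1,5-dien-3-ol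
Product: 13 (3S)-2-[(1S,6R)-4-methyl-6-(pinacolboryl)cyclohex-3-en-1-yl]hexa-1,5-dien-3-ol
Conditions: Bu4NF, THF, 0 °C → rt; aq. NH4Cl
Reagents that add atoms: none
Why: Fluoride cleavage of the silyl ether; a secondary alkyl pinacol boronate forms at most a reversible fluoride adduct, so O8 is unmasked while O6 is still a C–B bond.

Step 10
Reactants: 14 angelic acid [(Z)-2-methylbut-2-enoic acid]
Product: 15 angelic 2,4,6-trichlorobenzoic anhydride [(Z)-2-methylbut-2-enoic 2,4,6-trichlorobenzoic anhydride]
Conditions: 2,4,6-trichlorobenzoyl chloride, Et3N, toluene, 0 °C → rt; filter off Et3NH+Cl−; kept as a toluene solution under argon at −20 °C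
Reagents that add atoms: 2,4,6-trichlorobenzoyl chloride, O=C(Cl)c1c(Cl)cc(Cl)cc1Cl
Why: Acylation of the triethylammonium carboxylate by the hindered acid chloride (first stage of the Yamaguchi esterification) gives the mixed anhydride without touching the Z alkene, since no nucleophilic catalyst is present; one batch serves steps 11 and 19.

Step 11
Reactants: 13 (3S)-2-[(1S,6R)-4-methyl-6-(pinacolboryl)cyclohex-3-en-1-yl]hexa-1,5-dien-3-ol; 15 angelic 2,4,6-trichlorobenzoic anhydride
Product: 16 (3S)-2-[(1S,6R)-4-methyl-6-(pinacolboryl)cyclohex-3-en-1-yl]hexa-1,5-dien-3-yl (Z)-2-methylbut-2-enoate (C8 angelate of 13)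
Conditions: 15 (1.5 equiv, toluene solution), toluene, 75 °C
Reagents that add atoms: none
Why: Second stage of the Yamaguchi esterification run thermally without DMAP or free amine, the conditions that acylate hindered alcohols with angelic acid without Z-to-E isomerisation; the alcohol attacks the unhindered angeloyl carbonyl of 15 and the C8–O bond is not broken.

Step 12
Reactants: 16 C8 angelate, C6 pinacol boronate
Product: 17 C6 alcohol (O6 cis to the chain), C8 angelate
Conditions: NaBO3·4H2O, THF/H2O, rt
Reagents that add atoms: sodium perborate, [Na+].OO[B-](O)(O)O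
Why: Perborate oxidation of a secondary alkyl boronate; carbon migrates from boron to oxygen with retention, so O6 ends cis to the chain, and the mild pH spares the ester.

Step 13
Reactants: 17 C6 alcohol, C8 angelate
Product: 18 C6 triethylsilyl ether, C8 angelate
Conditions: Et3SiCl, imidazole, DMF, 0 °C → rt
Reagents that add atoms: chlorotriethylsilane, CC[Si](CC)(CC)Cl
Why: Standard silylation; triethylsilyl is chosen because buffered fluoride removes it at the end beside epoxide, chlorohydrin and angelates.

Step 14
Reactants: 18 C6 triethylsilyl ether, C8 angelate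
Product: 19 C5 allylic alcohol (5-hydroxyl trans to O6, C3=C4 retained)
Conditions: SeO2 (0.5 equiv), tBuOOH, CH2Cl2, rt
Reagents that add atoms: tert-butyl hydroperoxide, CC(C)(C)OO (oxygen relayed through selenium dioxide, O=[Se]=O)
Why: Riley allylic oxidation (ene reaction of SeO2 at C3 with loss of a C5 hydrogen, then [2,3]-shift of oxygen to C5) follows the rule that the ring CH2 next to the more substituted alkene carbon is oxidised; delivery anti to O6 should give mainly the 5-epimer, which step 15 erases.

Step 15
Reactants: 19 C5 allylic alcohol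
Product: 20 C5 enone (C5 ketone conjugated with C3=C4)
Conditions: Dess–Martin periodinane, CH2Cl2, 0 °C → rt
Reagents that add atoms: none
Why: Dess–Martin oxidation of a secondary allylic alcohol; both C5 epimers and any enone already present converge.

Step 16
Reactants: 20 C5 enone
Product: 21 C5 allylic alcohol with the 5-hydroxyl cis to O6
Conditions: NaBH4, CeCl3·7H2O, MeOH, −78 °C
Reagents that add atoms: none
Why: Luche 1,2-reduction; with the chain equatorial the C6 silyloxy group is axial, and hydride should add axially on the face anti to it, giving the pseudo-equatorial C5 hydroxyl cis to O6.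

Step 17
Reactants: 21 cis C5 allylic alcohol
Product: 22 3,4-epoxy alcohol with the epoxide syn to O5
Conditions: VO(acac)2 (5 mol %), tBuOOH, CH2Cl2, 0 °C → rt
Reagents that add atoms: tert-butyl hydroperoxide, CC(C)(C)OO
Why: Vanadium-catalysed hydroxyl-directed epoxidation of a cyclic allylic alcohol delivers oxygen syn to O5 and leaves the two undirected alkenes alone.

Step 18
Reactants: 22 3,4-epoxy alcohol
Product: 23 chlorohydrin (3-chloro anti to the 4-hydroxyl; 4- and 5-hydroxyls free)
Conditions: Ti(OiPr)4, Et2NH·HCl, CH2Cl2, rt
Reagents that add atoms: diethylammonium chloride, CCNCC.Cl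
Why: Titanium-mediated opening of a 2,3-epoxy alcohol by chloride at the carbon remote from the carbinol (C3), which is also the less substituted carbon and the one reached by trans-diaxial opening with the chain equatorial; inversion at C3 puts chlorine anti to the C4 hydroxyl.

Step 19
Reactants: 23 chlorohydrin; 15 angelic 2,4,6-trichlorobenzoic anhydride
Product: 24 C5,C8 bis-angelate
Conditions: 15 (2 equiv, toluene solution), toluene, 80 °C
Reagents that add atoms: none
Why: Second thermal Yamaguchi-type angeloylation with the preformed mixed anhydride; only the secondary C5 hydroxyl should react, the tertiary C4 hydroxyl being inert and O6 silylated, and the absence of base keeps the trans-diaxial chlorohydrin from closing.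

Step 20
Reactants: 24 C5,C8 bis-angelate; 25 2-methylbut-2-ene
Product: 26 prenyl compound (C10=C11 trisubstituted alkene)
Conditions: second-generation Grubbs catalyst (H2IMes)(PCy3)Cl2Ru=CHPh (5 mol %), 2-methylbut-2-ene/CH2Cl2, 40 °C
Reagents that add atoms: none
Why: Cross-metathesis of the monosubstituted alkene with excess 2-methylbut-2-ene installs the prenyl terminus; the hindered 1,1-disubstituted C7 alkene and the conjugated angelates should not engage.

Step 21
Reactants: 26 prenyl compound
Product: 27 (10R)-10,11-epoxide, O6 triethylsilyl ether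
Conditions: D-fructose-derived Shi ketone (1.0 equiv), KHSO5 (as Oxone, 2KHSO5·KHSO4·K2SO4), NaHCO3, Bu4NHSO4, MeCN/aq. Na2EDTA, pH 7–8, 0 °C
Reagents that add atoms: potassium peroxymonosulfate, [K+].[O-]S(=O)(=O)OO
Why: Shi epoxidation by a chiral dioxirane through a spiro transition state attacks the most electron-rich alkene and sets C10 as R under reagent control, the 1,1-disubstituted and conjugated alkenes being slower; the hydrogencarbonate-buffered variant with a full equivalent of ketone is chosen over the carbonate-buffered catalytic one because the trans-diaxial chlorohydrin would close to the epoxide at higher pH.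

Step 22
Reactants: 27 (10R)-10,11-epoxide, O6 triethylsilyl ether
Product: 28 CNP0158207.1 (1R,3S,4S,5S,6S,8S,10R)
Conditions: Bu4NF, AcOH (1:1), THF, 0 °C → rt
Reagents that add atoms: none
Why: Fluoride desilylation buffered with acetic acid; near-neutral conditions should avoid epoxide opening, chlorohydrin closure and migration of the C5 angelate to O6.

## Compound list

1 | (S)-2-aminopent-4-enoic acid (L-allylglycine) | N[C@@H](CC=C)C(=O)O | starting material
2 | (S)-2-hydroxypent-4-enoic acid | O[C@@H](CC=C)C(=O)O | intermediate
3 | (S)-2-hydroxy-N-methoxy-N-methylpent-4-enamide | O[C@@H](CC=C)C(=O)N(C)OC | intermediate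
4 | (S)-2-[(tert-butyldimethylsilyl)oxy]-N-methoxy-N-methylpent-4-enamide | C=CC[C@H](O[Si](C)(C)C(C)(C)C)C(=O)N(C)OC | intermediate
5 | ethynylmagnesium bromide | C#C[Mg]Br | starting material
6 | (S)-4-[(tert-butyldimethylsilyl)oxy]hept-6-en-1-yn-3-one | C=CC[C@H](O[Si](C)(C)C(C)(C)C)C(=O)C#C | intermediate
7 | bis(pinacolato)diboron | CC1(C)OB(OC1(C)C)B1OC(C)(C)C(C)(C)O1 | starting material
8 | (S,E)-4-[(tert-butyldimethylsilyl)oxy]-1-(4,4,5,5-tetramethyl-1,3,2-dioxaborolan-2-yl)hepta-1,6-dien-3-one | C=CC[C@H](O[Si](C)(C)C(C)(C)C)C(=O)/C=C/B1OC(C)(C)C(C)(C)O1 | intermediate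
9 | (S,Z)-4-[(tert-butyldimethylsilyl)oxy]-1-(4,4,5,5-tetramethyl-1,3,2-dioxaborolan-2-yl)hepta-1,6-dien-3-one | C=CC[C@H](O[Si](C)(C)C(C)(C)C)C(=O)/C=C\B1OC(C)(C)C(C)(C)O1 | intermediate
10 | isoprene (2-methylbuta-1,3-diene) | C=CC(C)=C | starting material
11 | (2S)-2-[(tert-butyldimethylsilyl)oxy]-1-[(1S,6R)-4-methyl-6-(4,4,5,5-tetramethyl-1,3,2-dioxaborolan-2-yl)cyclohex-3-en-1-yl]pent-4-en-1-one | O=C([C@H](CC=C)O[Si](C)(C)C(C)(C)C)[C@H]1CC=C(C)C[C@H]1B1OC(C)(C)C(C)(C)O1 | intermediate
12 | tert-butyldimethylsilyl ether of (3S)-2-[(1S,6R)-4-methyl-6-(pinacolboryl)cyclohex-3-en-1-yl]hexa-1,5-dien-3-ol | C=C([C@H](CC=C)O[Si](C)(C)C(C)(C)C)[C@H]1CC=C(C)C[C@H]1B1OC(C)(C)C(C)(C)O1 | intermediate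
13 | (3S)-2-[(1S,6R)-4-methyl-6-(pinacolboryl)cyclohex-3-en-1-yl]hexa-1,5-dien-3-ol | C=C([C@H](CC=C)O)[C@H]1CC=C(C)C[C@H]1B1OC(C)(C)C(C)(C)O1 | intermediate
14 | angelic acid, (Z)-2-methylbut-2-enoic acid | C/C=C(/C)C(=O)O | starting material
15 | angelic 2,4,6-trichlorobenzoic anhydride, (Z)-2-methylbut-2-enoic 2,4,6-trichlorobenzoic anhydride | C/C=C(/C)C(=O)OC(=O)c1c(Cl)cc(Cl)cc1Cl | intermediate
16 | (3S)-2-[(1S,6R)-4-methyl-6-(pinacolboryl)cyclohex-3-en-1-yl]hexa-1,5-dien-3-yl (Z)-2-methylbut-2-enoate (C8 angelate of 13, C6 pinacol boronate cis to the chain) | C=C([C@H](CC=C)OC(=O)/C(C)=C\C)[C@H]1CC=C(C)C[C@H]1B1OC(C)(C)C(C)(C)O1 | intermediate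
17 | C6 alcohol, O6 cis to the chain, C8 angelate (1R,6R,8S) | C=C([C@H](CC=C)OC(=O)/C(C)=C\C)[C@H]1CC=C(C)C[C@H]1O | intermediate
18 | C6 triethylsilyl ether of 17 (1R,6R,8S) | C=C([C@H](CC=C)OC(=O)/C(C)=C\C)[C@H]1CC=C(C)C[C@H]1O[Si](CC)(CC)CC | intermediate
19 | C5 allylic alcohol of 18, 5-hydroxyl trans to O6 | C=C([C@H](CC=C)OC(=O)/C(C)=C\C)[C@H]1CC=C(C)[C@H](O)[C@H]1O[Si](CC)(CC)CC | intermediate
20 | C5 enone (4-methyl-5-oxocyclohex-3-ene ring, C6 silyloxy cis to the chain) | C=C([C@H](CC=C)OC(=O)/C(C)=C\C)[C@H]1CC=C(C)C(=O)[C@H]1O[Si](CC)(CC)CC | intermediate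
21 | C5 allylic alcohol, 5-hydroxyl cis to O6 | C=C([C@H](CC=C)OC(=O)/C(C)=C\C)[C@H]1CC=C(C)[C@@H](O)[C@H]1O[Si](CC)(CC)CC | intermediate
22 | 3,4-epoxy alcohol, epoxide syn to O5 and O6 | C=C([C@H](CC=C)OC(=O)/C(C)=C\C)[C@H]1C[C@H]2O[C@@]2(C)[C@@H](O)[C@H]1O[Si](CC)(CC)CC | intermediate
23 | chlorohydrin (1R,3S,4S,5S,6S,8S): 3-chloro anti to the 4-hydroxyl; 4,5-diol; O6 triethylsilyl ether; C8 angelate | C=C([C@H](CC=C)OC(=O)/C(C)=C\C)[C@H]1C[C@H](Cl)[C@@](C)(O)[C@@H](O)[C@H]1O[Si](CC)(CC)CC | intermediate
24 | C5,C8 bis-angelate of 23 | C=C([C@H](CC=C)OC(=O)/C(C)=C\C)[C@H]1C[C@H](Cl)[C@@](C)(O)[C@@H](OC(=O)/C(C)=C\C)[C@H]1O[Si](CC)(CC)CC | intermediate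
25 | 2-methylbut-2-ene | CC=C(C)C | starting material
26 | prenyl compound (C10=C11 alkene), O6 triethylsilyl ether | C=C([C@H](CC=C(C)C)OC(=O)/C(C)=C\C)[C@H]1C[C@H](Cl)[C@@](C)(O)[C@@H](OC(=O)/C(C)=C\C)[C@H]1O[Si](CC)(CC)CC | intermediate
27 | (10R)-10,11-epoxide, O6 triethylsilyl ether of the target | C=C([C@H](C[C@H]1OC1(C)C)OC(=O)/C(C)=C\C)[C@H]1C[C@H](Cl)[C@@](C)(O)[C@@H](OC(=O)/C(C)=C\C)[C@H]1O[Si](CC)(CC)CC | intermediate
28 | CNP0158207.1 (1R,3S,4S,5S,6S,8S,10R) | C=C([C@H](C[C@H]1OC1(C)C)OC(=O)/C(C)=C\C)[C@H]1C[C@H](Cl)[C@@](C)(O)[C@@H](OC(=O)/C(C)=C\C)[C@H]1O | target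

## Step count and least certain steps

Total: 22 steps. Longest linear sequence: 21 steps (1 → 28 through steps 1–9 and 11–22); step 10 is a one-step side branch that supplies 15. Compounds 1, 5, 7, 10, 14 and 25 are purchased.

**Step 7 (key step).** Facial selectivity may be poor or reversed if rotation about C7–C8 does not settle in the dipole-opposed conformer; a conformer with the C8 hydrogen eclipsing the carbonyl would put the silyloxy and allyl groups on opposite faces. The Z geometry may also be lost by Lewis-acid-mediated isomerisation before cycloaddition, which would give trans C1/C6, and isoprene may oligomerise. The fallback replaces conformational control by a covalent chelate in the C8-epimeric series and corrects C8 afterwards. It sets out from 3. Mitsunobu inversion with 4-nitrobenzoic acid (PPh3, diisopropyl azodicarboxylate) gives (R)-1-[methoxy(methyl)amino]-1-oxopent-4-en-2-yl 4-nitrobenzoate F1, and methanolysis (K2CO3, MeOH) gives (R)-2-hydroxy-N-methoxy-N-methylpent-4-enamide F2. Excess 5 gives (R)-4-hydroxyhept-6-en-1-yn-3-one F3, and the conditions of steps 5 and 6 give the (R,E)-boryl hydroxy enone F4 and the (R,Z)-boryl hydroxy enone F5. With two equivalents of Et2AlCl the hydroxyl becomes an aluminium alkoxide bound to the carbonyl oxygen, which locks the allyl arm on one face, so 10 should add to the other and give the 8-epi hydroxy ketone adduct F6 with C1 and C6 as in 11. Mitsunobu esterification of this α-hydroxy ketone with 14 inverts C8 and installs the ester, giving the (8S)-angelate ketone F7, and the methylenation of step 8 comes back to the route at 16.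

**Step 6.** The photostationary mixture may be unfavourable if the enone chromophores of 8 and 9 are sensitised at similar rates. The triplet enone may also undergo intramolecular [2+2] cycloaddition onto the allyl arm, for which a hepta-1,6-dien-3-one is set up. The fallback builds the Z alkene thermally and sets out from 6, skipping step 5. Anti addition of hydrogen iodide (LiI, AcOH, MeCN, rt) gives (S,Z)-4-[(tert-butyldimethylsilyl)oxy]-1-iodohepta-1,6-dien-3-one F8. Stereoretentive Miyaura borylation with 7 (PdCl2(dppf), KOAc, dioxane, 60 °C) comes back at 9.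

**Step 14.** Hydrogen abstraction from the C4 methyl may compete, the adjacent C6 silyloxy group may slow the ene reaction, and the other two alkenes may be oxidised slowly. The fallback replaces C–H oxidation by a carbonyl transposition and sets out from 18. NOCl (CH2Cl2, −20 °C) adds to the trisubstituted alkene with nitrogen at C3 and chloride at C4, giving after tautomerisation the α-chloro oxime F9. Pyridine removes HCl into the ring to give the conjugated oxime F10. Oxime exchange with glyoxylic acid frees the transposed enone F11 (C3 ketone, C4=C5). H2O2/NaOH at 0 °C epoxidises it anti to O6 to give epoxy ketone F12. Wharton transposition (N2H4·H2O, AcOH, MeOH) restores the C3=C4 alkene with oxygen on C5 and comes back at 19.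

**Step 18.** Under Lewis-acid activation chloride may attack the tertiary carbon C4 in a carbocation-like opening. The fallback does without the epoxide and sets out from 21. tert-Butyl hypochlorite in aqueous acetone at 0 °C forms the chloronium ion reversibly; only the ion anti to O5 and O6 can be opened trans-diaxially by water at C4 with the chain equatorial. This comes back at 23 and makes no new compound.

**Step 19.** The C5 hydroxyl lies between the quaternary C4 and the silylated C6 and may acylate slowly; prolonged heating could then bring Z-to-E isomerisation of the angelate or acid-promoted loss of the triethylsilyl group by the liberated 2,4,6-trichlorobenzoic acid. The fallback builds the Z alkene on the ester before the chlorohydrin exists and sets out from 22. Esterification with 2-[bis(2,2,2-trifluoroethoxy)phosphoryl]propanoic acid (DCC, cat. DMAP) gives the C5 phosphonopropanoate F13. Still–Gennari olefination with acetaldehyde (KN(SiMe3)2, 18-crown-6, THF, −78 °C) gives the epoxy bis-angelate F14. Opening with LiCl/AcOH in THF, guided by sterics and trans-diaxial opening alone, comes back at 24.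

## Further compounds

F1 | step 7 | (R)-1-[methoxy(methyl)amino]-1-oxopent-4-en-2-yl 4-nitrobenzoate | C=CC[C@@H](OC(=O)c1ccc(cc1)[N+](=O)[O-])C(=O)N(C)OC
F2 | step 7 | (R)-2-hydroxy-N-methoxy-N-methylpent-4-enamide | C=CC[C@@H](O)C(=O)N(C)OC
F3 | step 7 | (R)-4-hydroxyhept-6-en-1-yn-3-one | C=CC[C@@H](O)C(=O)C#C
F4 | step 7 | (R,E)-4-hydroxy-1-(4,4,5,5-tetramethyl-1,3,2-dioxaborolan-2-yl)hepta-1,6-dien-3-one | C=CC[C@@H](O)C(=O)/C=C/B1OC(C)(C)C(C)(C)O1
F5 | step 7 | (R,Z)-4-hydroxy-1-(4,4,5,5-tetramethyl-1,3,2-dioxaborolan-2-yl)hepta-1,6-dien-3-one | C=CC[C@@H](O)C(=O)/C=C\B1OC(C)(C)C(C)(C)O1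
F6 | step 7 | 8-epi hydroxy ketone adduct, (2R)-2-hydroxy-1-[(1S,6R)-4-methyl-6-(pinacolboryl)cyclohex-3-en-1-yl]pent-4-en-1-one | O=C([C@@H](CC=C)O)[C@H]1CC=C(C)C[C@H]1B1OC(C)(C)C(C)(C)O1
F7 | step 7 | (8S)-angelate ketone, C7 ketone analogue of 16 | O=C([C@H](CC=C)OC(=O)/C(C)=C\C)[C@H]1CC=C(C)C[C@H]1B1OC(C)(C)C(C)(C)O1
F8 | step 6 | (S,Z)-4-[(tert-butyldimethylsilyl)oxy]-1-iodohepta-1,6-dien-3-one | C=CC[C@H](O[Si](C)(C)C(C)(C)C)C(=O)/C=C\I
F9 | step 14 | α-chloro oxime (C3 oxime, C4 chloride) from 18 | C=C([C@H](CC=C)OC(=O)/C(C)=C\C)[C@H]1CC(=NO)[C@@](C)(Cl)C[C@H]1O[Si](CC)(CC)CC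
F10 | step 14 | conjugated oxime (C3 oxime, C4=C5) | C=C([C@H](CC=C)OC(=O)/C(C)=C\C)[C@H]1CC(=NO)C(C)=C[C@H]1O[Si](CC)(CC)CC
F11 | step 14 | transposed enone (C3 ketone, C4=C5) | C=C([C@H](CC=C)OC(=O)/C(C)=C\C)[C@H]1CC(=O)C(C)=C[C@H]1O[Si](CC)(CC)CC
F12 | step 14 | 4,5-epoxy C3 ketone, epoxide anti to O6 | C=C([C@H](CC=C)OC(=O)/C(C)=C\C)[C@H]1CC(=O)[C@]2(C)O[C@@H]2[C@H]1O[Si](CC)(CC)CC
F0 | step 18 | none | none
F13 | step 19 | C5 2-[bis(2,2,2-trifluoroethoxy)phosphoryl]propanoate of 22 (mixture at the phosphonate carbon) | C=C([C@H](CC=C)OC(=O)/C(C)=C\C)[C@H]1C[C@H]2O[C@@]2(C)[C@@H](OC(=O)C(C)P(=O)(OCC(F)(F)F)OCC(F)(F)F)[C@H]1O[Si](CC)(CC)CC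
F14 | step 19 | epoxy bis-angelate (C5 angelate of 22) | C=C([C@H](CC=C)OC(=O)/C(C)=C\C)[C@H]1C[C@H]2O[C@@]2(C)[C@@H](OC(=O)/C(C)=C\C)[C@H]1O[Si](CC)(CC)CC
A1 | alternative 1 | 2,3-epoxy alcohol with C8 configured, O4/O5 acetonide | OC[C@@]1(O[C@H]1CC=C(C)C)[C@H]2C[C@H](Cl)[C@@](C)(OC(C)(C)O3)[C@@H]3[C@H]2O
A2 | alternative 1 | (E)-trisubstituted primary allylic alcohol precursor of A1 | OC/C(=C/CC=C(C)C)[C@H]1C[C@H](Cl)[C@@](C)(OC(C)(C)O2)[C@@H]2[C@H]1O
A3 | alternative 2 | cyclohexanone with C1 ketone, C3 hydroxyl, C4 tertiary carbinol, O5/O6 acetonide | O=C1C[C@H](O)[C@@](C)(O)[C@H]2OC(C)(C)O[C@@H]12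
A4 | alternative 2 | methyl 6-deoxy-3,4-O-isopropylidene-2-C-methyl-hex-5-enopyranoside, talo-type configuration at C2–C4 | COC1OC(=C)[C@@H]2OC(C)(C)O[C@@H]2[C@]1(C)O
A5 | alternative 3 | chlorohydrin ketol (C6 ketone, C1 ethyl ester, O5 4-methoxybenzyl ether) | CCOC(=O)[C@H]1C[C@H](Cl)[C@@](C)(O)[C@@H](OCc2ccc(OC)cc2)C1=O
A6 | alternative 3 | ethyl 4-[(4-methoxybenzyl)oxy]-3-oxobutanoate | CCOC(=O)CC(=O)COCc1ccc(OC)cc1
A7 | alternative 3 | 3-chlorobut-3-en-2-one | CC(=O)C(Cl)=C
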